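**Plan**

- Ring numbering: C1 (ester-bearing alkene carbon), C2, C3 (OAc), C4, C5 (Me) and C6 (oxirane), C7, C8 (i-Pr), C9, C10 (OAc), C11 (second ester), C12, C13, C14. Enabling feature: C1 carries ring carbon C14 trans to C3 and the ester cis to C3, the pattern of a 1,1-dibromoalkene whose two bromines differ by their position relative to C3.
- Cuts, in retrosynthetic order: the oxirane oxygen from C5=C6; C11–CO2Me (back to the C11≡C12 alkyne) and C1–CO2Me (back to C1–Br); ring bond C14–C1; C12–C13; C6–C7; then C10–C11, C8–C9 and C4–C5.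
- Forward: a C2–C6 alkyne and a C7–C12 alkenyl bromide are joined at C6–C7 (carboalumination/Negishi), and the enyne and the C1 dibromoalkene are added. The 14-membered ring, the only carbocycle, closes at C14–C1 by hydroboration/B-alkyl Suzuki coupling; the oxirane is made last.
- Stereocentres: C3 from (S)-glycidol; C10 by Noyori transfer hydrogenation of a ynone; C5/C6 by Shi epoxidation with the L-fructose-derived ketone.
- Alkene geometry: C5=C6 from syn-methylalumination; C7=C8 from syn-bromoallylation; C1=C2 from the site-selective coupling and retentive carbonylation; C11=C12 from hydroxyl-directed trans-hydrostannation and retentive carbonylation.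

Key step: step 16

Assumption: the ring numbering above is used for the corresponding atoms of all intermediates, and the macrocycle names follow it instead of lowest locants.

**Route**

Step 1
Reactants: 1 (S)-glycidol
Product: 2 (R)-triethyl(oxiran-2-ylmethoxy)silane
Conditions: Et3SiCl, imidazole, CH2Cl2, 0 °C
Reagents that add atoms: chlorotriethylsilane (CC[Si](Cl)(CC)CC)
Why: Silylation of the primary alcohol (silyl ether protection) leaves the epoxide and its stereocentre untouched and rules out Payne rearrangement in the next step.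

Step 2
Reactants: 2 (R)-triethyl(oxiran-2-ylmethoxy)silane; 3 ethynyltrimethylsilane
Product: 5 (2R)-1-(triethylsilyloxy)-5-(trimethylsilyl)pent-4-yn-2-ol, via lithium (trimethylsilyl)acetylide 4 (not isolated)
Conditions: 3, n-BuLi, THF, −78 °C; BF3·OEt2; then 2, −78 °C
Reagents that add atoms: none
Why: BF3-promoted opening of a terminal epoxide by a lithium acetylide (Yamaguchi alkynylation) occurs at the unsubstituted carbon, so the glycidol stereocentre is carried over unchanged as C3.

Step 3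
Reactants: 5 (2R)-1-(triethylsilyloxy)-5-(trimethylsilyl)pent-4-yn-2-ol
Product: 6 (2R)-pent-4-yne-1,2-diol
Conditions: Bu4NF, THF, 0 °C → rt
Reagents that add atoms: none
Why: Fluoride cleaves both the alkynyl C–Si bond and the O–Si bond (fluoride desilylation), so the terminal alkyne diol should be obtained without touching the stereocentre.

Step 4
Reactants: 6 (2R)-pent-4-yne-1,2-diol
Product: 7 (4R)-4,5-bis(triethylsilyloxy)pent-1-yne
Conditions: Et3SiCl (2.2 equiv), imidazole, DMAP (cat.), CH2Cl2, 0 °C → rt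
Reagents that add atoms: chlorotriethylsilane (CC[Si](Cl)(CC)CC)
Why: Double silylation (silyl ether protection) masks both hydroxyls, the primary one as a triethylsilyl ether because that group can later be oxidised directly to the aldehyde.

Step 5
Reactants: 8 3-methylbut-1-yne; 9 allyl bromide
Product: 10 (1E)-1-bromo-2-(propan-2-yl)penta-1,4-diene
Conditions: PdBr2(PhCN)2 (cat.), neat allyl bromide (excess), sealed vessel, rt
Reagents that add atoms: none
Why: Palladium-catalysed bromoallylation of a terminal alkyne proceeds by syn-bromopalladation (bromine to the terminal carbon), insertion of allyl bromide and β-bromide elimination, which places bromine cis to the new CH2 group and so fixes the C7=C8 geometry.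

Step 6
Reactants: 10 (1E)-1-bromo-2-(propan-2-yl)penta-1,4-diene
Product: 12 (3E)-4-bromo-3-(propan-2-yl)but-3-enal, via diol 11 (not isolated)
Conditions: OsO4 (cat.), NaIO4, 2,6-lutidine, dioxane/H2O, rt
Reagents that add atoms: sodium periodate ([Na+].[O-]I(=O)(=O)=O)
Why: Lemieux–Johnson oxidation (catalytic dihydroxylation then periodate cleavage) should attack the monosubstituted alkene in preference to the bromine-deactivated trisubstituted one and give the C10 aldehyde, which is used crude.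

Step 7
Reactants: 12 (3E)-4-bromo-3-(propan-2-yl)but-3-enal; 3 ethynyltrimethylsilane
Product: 14 rac-(5E)-6-bromo-5-(propan-2-yl)-1-(trimethylsilyl)hex-5-en-1-yn-3-ol, via bromomagnesium (trimethylsilyl)acetylide 13 (not isolated)
Conditions: 3, EtMgBr, THF, 0 °C → rt; then 12, −78 → 0 °C; aq. NH4Cl
Reagents that add atoms: none
Why: 1,2-Addition of an alkynyl Grignard reagent, which is less basic than a lithium acetylide and so should not enolise the β,γ-unsaturated aldehyde, forms the C10–C11 bond, and the carbinol is deliberately made racemic because its configuration is set in step 9.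

Step 8
Reactants: 14 rac-(5E)-6-bromo-5-(propan-2-yl)-1-(trimethylsilyl)hex-5-en-1-yn-3-ol
Product: 15 (5E)-6-bromo-5-(propan-2-yl)-1-(trimethylsilyl)hex-5-en-1-yn-3-one
Conditions: Dess–Martin periodinane, pyridine, CH2Cl2, 0 °C
Reagents that add atoms: none
Why: Dess–Martin oxidation of a propargylic alcohol is mild and buffered, so the β,γ-alkene is not expected to move into conjugation with the ynone.

Step 9
Reactants: 15 (5E)-6-bromo-5-(propan-2-yl)-1-(trimethylsilyl)hex-5-en-1-yn-3-one
Product: 16 (3R,5E)-6-bromo-5-(propan-2-yl)-1-(trimethylsilyl)hex-5-en-1-yn-3-ol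
Conditions: Ru[(R,R)-TsDPEN](p-cymene) (cat.), i-PrOH, rt
Reagents that add atoms: none
Why: Noyori asymmetric transfer hydrogenation of an alkynyl ketone under base-free conditions delivers hydride to one face, the alkyne taking the place of the aryl group in the usual model, so the (R,R)-catalyst should set C10 as R.

Step 10
Reactants: 16 (3R,5E)-6-bromo-5-(propan-2-yl)-1-(trimethylsilyl)hex-5-en-1-yn-3-ol
Product: 17 tert-butyl{[(3R,5E)-6-bromo-5-(propan-2-yl)-1-(trimethylsilyl)hex-5-en-1-yn-3-yl]oxy}dimethylsilane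
Conditions: TBSCl, imidazole, DMF, rt
Reagents that add atoms: tert-butylchlorodimethylsilane (CC(C)(C)[Si](C)(C)Cl)
Why: Silylation (silyl ether protection) gives a C10 ether that survives all steps up to step 20 and is more robust than the C3 triethylsilyl ether.

Step 11
Reactants: 7 (4R)-4,5-bis(triethylsilyloxy)pent-1-yne; 17 tert-butyl{[(3R,5E)-6-bromo-5-(propan-2-yl)-1-(trimethylsilyl)hex-5-en-1-yn-3-yl]oxy}dimethylsilane
Product: 20 (3R,5E,7E,10R)-3-(tert-butyldimethylsilyloxy)-8-methyl-5-(propan-2-yl)-10,11-bis(triethylsilyloxy)-1-(trimethylsilyl)undeca-5,7-dien-1-yne, via alkenylalane 18 (not isolated), via alkenylzinc chloride 19 (not isolated)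
Conditions: 7, AlMe3, Cp2ZrCl2 (cat.), CH2Cl2, 0 °C → rt; then ZnCl2, Pd(PPh3)4 (cat.), 17, THF, rt → 40 °C
Reagents that add atoms: trimethylaluminium (C[Al](C)C)
Why: Zirconium-catalysed syn-methylalumination of the terminal alkyne puts methyl on C5 and the metal on C6 cis to it, and the Negishi coupling with alkenyl bromide 17 proceeds with retention at both partners, so the C6–C7 bond should form as the 5E,7E-diene.

Step 12
Reactants: 20 (3R,5E,7E,10R)-3-(tert-butyldimethylsilyloxy)-8-methyl-5-(propan-2-yl)-10,11-bis(triethylsilyloxy)-1-(trimethylsilyl)undeca-5,7-dien-1-yne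
Product: 21 (3R,5E,7E,10R)-3-(tert-butyldimethylsilyloxy)-8-methyl-5-(propan-2-yl)-10,11-bis(triethylsilyloxy)undeca-5,7-dien-1-yne
Conditions: K2CO3 (cat.), MeOH/THF, 0 °C
Reagents that add atoms: none
Why: Base-catalysed methanolysis cleaves the alkynyl C–Si bond within minutes (protodesilylation), whereas alkyl silyl ethers, the primary triethylsilyl ether included, are stable at 0 °C.

Step 13
Reactants: 21 (3R,5E,7E,10R)-3-(tert-butyldimethylsilyloxy)-8-methyl-5-(propan-2-yl)-10,11-bis(triethylsilyloxy)undeca-5,7-dien-1-yne; 22 vinyl bromide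
Product: 23 (5R,7E,9E,12R)-5-(tert-butyldimethylsilyloxy)-10-methyl-7-(propan-2-yl)-12,13-bis(triethylsilyloxy)trideca-1,7,9-trien-3-yne
Conditions: 22 (excess, THF solution), Pd(PPh3)4 (cat.), CuI (cat.), i-Pr2NH, THF, 0 °C → rt
Reagents that add atoms: none
Why: Sonogashira coupling of the terminal alkyne with vinyl bromide forms the C12–C13 bond and gives the 1,3-enyne whose vinyl group becomes C13–C14.

Step 14
Reactants: 23 (5R,7E,9E,12R)-5-(tert-butyldimethylsilyloxy)-10-methyl-7-(propan-2-yl)-12,13-bis(triethylsilyloxy)trideca-1,7,9-trien-3-yne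
Product: 24 (2R,4E,6E,9R)-9-(tert-butyldimethylsilyloxy)-4-methyl-7-(propan-2-yl)-2-(triethylsilyloxy)trideca-4,6,12-trien-10-ynal
Conditions: (COCl)2, DMSO, CH2Cl2, −78 → −40 °C; Et3N, −78 → 0 °C
Reagents that add atoms: none
Why: Under Swern conditions a primary triethylsilyl ether is cleaved and oxidised directly to the aldehyde while secondary silyl ethers persist (selective Swern oxidation of primary silyl ethers), and the α-silyloxy aldehyde is used at once so that C3 does not epimerise.

Step 15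
Reactants: 24 (2R,4E,6E,9R)-9-(tert-butyldimethylsilyloxy)-4-methyl-7-(propan-2-yl)-2-(triethylsilyloxy)trideca-4,6,12-trien-10-ynal
Product: 25 (3R,5E,7E,10R)-1,1-dibromo-10-(tert-butyldimethylsilyloxy)-5-methyl-8-(propan-2-yl)-3-(triethylsilyloxy)tetradeca-1,5,7,13-tetraen-11-yne
Conditions: CBr4, PPh3, Zn, CH2Cl2, rt (ylide preformed); then 24, 0 °C
Reagents that add atoms: tetrabromomethane (BrC(Br)(Br)Br)
Why: Ramirez dibromo-olefination (first stage of the Corey–Fuchs sequence) with the zinc-generated ylide converts the aldehyde into the C1 dibromoalkene under non-acidic conditions that spare the triethylsilyl ether.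

Step 16
Reactants: 25 (3R,5E,7E,10R)-1,1-dibromo-10-(tert-butyldimethylsilyloxy)-5-methyl-8-(propan-2-yl)-3-(triethylsilyloxy)tetradeca-1,5,7,13-tetraen-11-yne
Product: 27 (1Z,3R,5E,7E,10R)-1-bromo-10-(tert-butyldimethylsilyloxy)-5-methyl-8-(propan-2-yl)-3-(triethylsilyloxy)cyclotetradeca-1,5,7-trien-11-yne, via B-alkyl-9-BBN borane 26 (not isolated)
Conditions: 9-BBN-H dimer, THF, 0 °C → rt; then slow addition to Pd(dppf)Cl2 (cat.), AsPh3, Cs2CO3, DMF/THF/H2O, 50 °C, ca. 1 mM
Reagents that add atoms: none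
Why: 9-BBN adds B–H syn and anti-Markovnikov to the only monosubstituted alkene (C13=C14), putting boron on C14, far faster than to the hindered internal C11≡C12 alkyne, the trisubstituted diene or the electron-poor dibromoalkene; zerovalent palladium then inserts into the C1–Br bond trans to C3, the borane is transferred to palladium as its base-derived ate complex, and reductive elimination forms the sp3–sp2 bond C14–C1. The closest known reaction types are the B-alkyl Suzuki–Miyaura macrocyclisation of alkenyl halides and the trans-selective monocoupling of 1,1-dibromoalkenes. The 14-membered ring, the only ring formed, is closed by intramolecular cross-coupling under pseudo-high dilution (slow addition of borane 26). No stereocentre is created; the C1=C2 geometry is fixed by the site of oxidative addition, so that C14 ends trans and the remaining bromine cis to C3. The step needs site selectivity between the two bromines, secured by the silyloxy-bearing C3 that shields the cis bromine and by the strain of a ring-cis closure, and it needs ring closure to outrun oligomerisation, secured by dilution and by the low reactivity of the hindered bromine left in 27.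

Step 17
Reactants: 27 (1Z,3R,5E,7E,10R)-1-bromo-10-(tert-butyldimethylsilyloxy)-5-methyl-8-(propan-2-yl)-3-(triethylsilyloxy)cyclotetradeca-1,5,7-trien-11-yne
Product: 28 (1Z,3R,5E,7E,10R)-1-bromo-10-(tert-butyldimethylsilyloxy)-5-methyl-8-(propan-2-yl)cyclotetradeca-1,5,7-trien-11-yn-3-ol
Conditions: PPTS (cat.), MeOH/CH2Cl2, 0 °C
Reagents that add atoms: none
Why: Mild acid-catalysed methanolysis (selective desilylation) removes a secondary triethylsilyl ether much faster than the tert-butyldimethylsilyl ether at C10.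

Step 18
Reactants: 28 (1Z,3R,5E,7E,10R)-1-bromo-10-(tert-butyldimethylsilyloxy)-5-methyl-8-(propan-2-yl)cyclotetradeca-1,5,7-trien-11-yn-3-ol
Product: 29 (1Z,3R,5E,7E,10R)-1-bromo-10-(tert-butyldimethylsilyloxy)-5-methyl-8-(propan-2-yl)cyclotetradeca-1,5,7-trien-11-yn-3-yl acetate
Conditions: Ac2O, pyridine, DMAP (cat.), CH2Cl2, 0 °C
Reagents that add atoms: acetic anhydride (CC(=O)OC(C)=O)
Why: DMAP-catalysed acetylation installs the C3 acetate before the C1 ester exists, so the C3 oxygen can never lactonise onto the cis ester.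

Step 19
Reactants: 29 (1Z,3R,5E,7E,10R)-1-bromo-10-(tert-butyldimethylsilyloxy)-5-methyl-8-(propan-2-yl)cyclotetradeca-1,5,7-trien-11-yn-3-yl acetate
Product: 30 methyl (1Z,3R,5E,7E,10R)-3-acetoxy-10-(tert-butyldimethylsilyloxy)-5-methyl-8-(propan-2-yl)cyclotetradeca-1,5,7-trien-11-yne-1-carboxylate
Conditions: PdCl2(PPh3)2 (cat.), CO (1 atm), MeOH, Et3N, DMF, 60 °C
Reagents that add atoms: carbon monoxide ([C-]#[O+]); methanol (CO)
Why: Palladium-catalysed methoxycarbonylation of the alkenyl bromide (Heck carbonylation: oxidative addition, CO insertion, methanolysis) proceeds with retention, so the ester should end cis to C3, and oxidative addition to the C–Br bond is expected to be faster than ionisation of the secondary allylic acetate.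

Step 20
Reactants: 30 methyl (1Z,3R,5E,7E,10R)-3-acetoxy-10-(tert-butyldimethylsilyloxy)-5-methyl-8-(propan-2-yl)cyclotetradeca-1,5,7-trien-11-yne-1-carboxylate
Product: 31 methyl (1Z,3R,5E,7E,10R)-3-acetoxy-10-hydroxy-5-methyl-8-(propan-2-yl)cyclotetradeca-1,5,7-trien-11-yne-1-carboxylate
Conditions: HF·pyridine, pyridine, THF, 0 °C → rt
Reagents that add atoms: none
Why: Buffered HF·pyridine (fluoride desilylation) cleaves the propargylic silyl ether without acyl migration or loss of the acetate and ester.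

Step 21
Reactants: 31 methyl (1Z,3R,5E,7E,10R)-3-acetoxy-10-hydroxy-5-methyl-8-(propan-2-yl)cyclotetradeca-1,5,7-trien-11-yne-1-carboxylate
Product: 32 methyl (1Z,3R,5E,7E,10R,11Z)-3-acetoxy-10-hydroxy-5-methyl-8-(propan-2-yl)-11-(tributylstannyl)cyclotetradeca-1,5,7,11-tetraene-1-carboxylate
Conditions: Bu3SnH, [Cp*RuCl]4 (cat.), CH2Cl2, rt
Reagents that add atoms: tributylstannane (CCCC[SnH](CCCC)CCCC)
Why: Ruthenium-catalysed trans-hydrostannation of the alkyne, steered by a hydrogen bond from the C10 hydroxyl to the chloride ligand, should deliver tin to C11 and hydrogen to C12 on opposite faces, leaving the alkenes and the enoate untouched.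

Step 22
Reactants: 32 methyl (1Z,3R,5E,7E,10R,11Z)-3-acetoxy-10-hydroxy-5-methyl-8-(propan-2-yl)-11-(tributylstannyl)cyclotetradeca-1,5,7,11-tetraene-1-carboxylate
Product: 33 dimethyl (1Z,3R,5E,7E,10R,11Z)-3-acetoxy-10-hydroxy-5-methyl-8-(propan-2-yl)cyclotetradeca-1,5,7,11-tetraene-1,11-dicarboxylate
Conditions: Pd(OAc)2 (cat.), AsPh3, 1,4-benzoquinone, CF3CO2H (cat.), CO (1 atm), MeOH, rt
Reagents that add atoms: carbon monoxide ([C-]#[O+]); methanol (CO)
Why: Hydroxyl-assisted oxidative methoxycarbonylation of the alkenylstannane (tin-to-palladium exchange at divalent palladium, CO insertion, methanolysis, benzoquinone reoxidation) replaces tin by CO2Me with retention, so the ester ends cis to C13 as in the target.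

Step 23
Reactants: 33 dimethyl (1Z,3R,5E,7E,10R,11Z)-3-acetoxy-10-hydroxy-5-methyl-8-(propan-2-yl)cyclotetradeca-1,5,7,11-tetraene-1,11-dicarboxylate
Product: 34 dimethyl (1Z,3R,5E,7E,10R,11Z)-3,10-diacetoxy-5-methyl-8-(propan-2-yl)cyclotetradeca-1,5,7,11-tetraene-1,11-dicarboxylate
Conditions: Ac2O, pyridine, DMAP (cat.), CH2Cl2, 0 °C
Reagents that add atoms: acetic anhydride (CC(=O)OC(C)=O)
Why: DMAP-catalysed acetylation of the secondary allylic alcohol is routine for α-(hydroxyalkyl)acrylates and is kept cold and brief to avoid allylic transposition.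

Step 24
Reactants: 34 dimethyl (1Z,3R,5E,7E,10R,11Z)-3,10-diacetoxy-5-methyl-8-(propan-2-yl)cyclotetradeca-1,5,7,11-tetraene-1,11-dicarboxylate
Product: 35 dimethyl (1Z,3R,5S,6S,7E,10R,11Z)-3,10-diacetoxy-5,6-epoxy-5-methyl-8-(propan-2-yl)cyclotetradeca-1,7,11-triene-1,11-dicarboxylate (CNP0359666.2)
Conditions: ent-Shi ketone (L-fructose-derived, from L-sorbose; cat.), KHSO5 (as 2KHSO5·KHSO4·K2SO4), K2CO3, Bu4NHSO4, aq. Na2B4O7 buffer, MeCN/CH2(OMe)2, 0 °C
Reagents that add atoms: potassium peroxymonosulfate ([K+].[O-]S(=O)(=O)OO)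
Why: Shi epoxidation through the spiro transition state of the chiral dioxirane should oxidise the methyl-substituted C5=C6 in preference to the isopropyl-flanked C7=C8 and the electron-poor enoates, and the L-fructose-derived ketone should deliver oxygen to the face that gives 5S,6S (the D-fructose-derived ketone would give 5R,6R).

**Compound list**

1 | (S)-glycidol | C1O[C@H]1CO | starting material
2 | (R)-triethyl(oxiran-2-ylmethoxy)silane | C1O[C@H]1CO[Si](CC)(CC)CC | intermediate
3 | ethynyltrimethylsilane | C[Si](C)(C)C#C | starting material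
4 | lithium (trimethylsilyl)acetylide (not isolated) | [Li]C#C[Si](C)(C)C | intermediate
5 | (2R)-1-(triethylsilyloxy)-5-(trimethylsilyl)pent-4-yn-2-ol | C[Si](C)(C)C#CC[C@@H](O)CO[Si](CC)(CC)CC | intermediate
6 | (2R)-pent-4-yne-1,2-diol | C#CC[C@@H](O)CO | intermediate
7 | (4R)-4,5-bis(triethylsilyloxy)pent-1-yne | C#CC[C@@H](O[Si](CC)(CC)CC)CO[Si](CC)(CC)CC | intermediate
8 | 3-methylbut-1-yne | CC(C)C#C | starting material
9 | allyl bromide (3-bromoprop-1-ene) | C=CCBr | starting material
10 | (1E)-1-bromo-2-(propan-2-yl)penta-1,4-diene (Br cis to the allyl CH2) | Br/C=C(/C(C)C)CC=C | intermediate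
11 | (4E)-5-bromo-4-(propan-2-yl)pent-4-ene-1,2-diol, racemic (not isolated) | Br/C=C(/C(C)C)CC(O)CO | intermediate
12 | (3E)-4-bromo-3-(propan-2-yl)but-3-enal | Br/C=C(/C(C)C)CC=O | intermediate
13 | bromo[(trimethylsilyl)ethynyl]magnesium, the bromomagnesium (trimethylsilyl)acetylide (not isolated) | Br[Mg]C#C[Si](C)(C)C | intermediate
14 | rac-(5E)-6-bromo-5-(propan-2-yl)-1-(trimethylsilyl)hex-5-en-1-yn-3-ol | Br/C=C(/C(C)C)CC(O)C#C[Si](C)(C)C | intermediate
15 | (5E)-6-bromo-5-(propan-2-yl)-1-(trimethylsilyl)hex-5-en-1-yn-3-one | Br/C=C(/C(C)C)CC(=O)C#C[Si](C)(C)C | intermediate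
16 | (3R,5E)-6-bromo-5-(propan-2-yl)-1-(trimethylsilyl)hex-5-en-1-yn-3-ol | Br/C=C(/C(C)C)C[C@@H](O)C#C[Si](C)(C)C | intermediate
17 | tert-butyl{[(3R,5E)-6-bromo-5-(propan-2-yl)-1-(trimethylsilyl)hex-5-en-1-yn-3-yl]oxy}dimethylsilane | Br/C=C(/C(C)C)C[C@@H](O[Si](C)(C)C(C)(C)C)C#C[Si](C)(C)C | intermediate
18 | dimethyl[(1E,4R)-2-methyl-4,5-bis(triethylsilyloxy)pent-1-en-1-yl]alumane (not isolated) | C[Al](C)/C=C(\C)C[C@@H](O[Si](CC)(CC)CC)CO[Si](CC)(CC)CC | intermediate
19 | chloro[(1E,4R)-2-methyl-4,5-bis(triethylsilyloxy)pent-1-en-1-yl]zinc (not isolated) | Cl[Zn]/C=C(\C)C[C@@H](O[Si](CC)(CC)CC)CO[Si](CC)(CC)CC | intermediate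
20 | (3R,5E,7E,10R)-3-(tert-butyldimethylsilyloxy)-8-methyl-5-(propan-2-yl)-10,11-bis(triethylsilyloxy)-1-(trimethylsilyl)undeca-5,7-dien-1-yne | CC[Si](CC)(CC)OC[C@H](O[Si](CC)(CC)CC)C/C(C)=C/C=C(/C(C)C)C[C@@H](O[Si](C)(C)C(C)(C)C)C#C[Si](C)(C)C | intermediate
21 | (3R,5E,7E,10R)-3-(tert-butyldimethylsilyloxy)-8-methyl-5-(propan-2-yl)-10,11-bis(triethylsilyloxy)undeca-5,7-dien-1-yne | CC[Si](CC)(CC)OC[C@H](O[Si](CC)(CC)CC)C/C(C)=C/C=C(/C(C)C)C[C@@H](O[Si](C)(C)C(C)(C)C)C#C | intermediate
22 | vinyl bromide (bromoethene) | C=CBr | starting material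
23 | (5R,7E,9E,12R)-5-(tert-butyldimethylsilyloxy)-10-methyl-7-(propan-2-yl)-12,13-bis(triethylsilyloxy)trideca-1,7,9-trien-3-yne | CC[Si](CC)(CC)OC[C@H](O[Si](CC)(CC)CC)C/C(C)=C/C=C(/C(C)C)C[C@@H](O[Si](C)(C)C(C)(C)C)C#CC=C | intermediate
24 | (2R,4E,6E,9R)-9-(tert-butyldimethylsilyloxy)-4-methyl-7-(propan-2-yl)-2-(triethylsilyloxy)trideca-4,6,12-trien-10-ynal | O=C[C@H](O[Si](CC)(CC)CC)C/C(C)=C/C=C(/C(C)C)C[C@@H](O[Si](C)(C)C(C)(C)C)C#CC=C | intermediate
25 | (3R,5E,7E,10R)-1,1-dibromo-10-(tert-butyldimethylsilyloxy)-5-methyl-8-(propan-2-yl)-3-(triethylsilyloxy)tetradeca-1,5,7,13-tetraen-11-yne | BrC(Br)=C[C@H](O[Si](CC)(CC)CC)C/C(C)=C/C=C(/C(C)C)C[C@@H](O[Si](C)(C)C(C)(C)C)C#CC=C | intermediate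
26 | 9-[(5R,7E,9E,12R)-14,14-dibromo-5-(tert-butyldimethylsilyloxy)-10-methyl-7-(propan-2-yl)-12-(triethylsilyloxy)tetradeca-7,9,13-trien-3-yn-1-yl]-9-borabicyclo[3.3.1]nonane (not isolated) | BrC(Br)=C[C@H](O[Si](CC)(CC)CC)C/C(C)=C/C=C(/C(C)C)C[C@@H](O[Si](C)(C)C(C)(C)C)C#CCCB1C2CCCC1CCC2 | intermediate
27 | (1Z,3R,5E,7E,10R)-1-bromo-10-(tert-butyldimethylsilyloxy)-5-methyl-8-(propan-2-yl)-3-(triethylsilyloxy)cyclotetradeca-1,5,7-trien-11-yne | Br/C1=C\[C@H](O[Si](CC)(CC)CC)C/C(C)=C/C=C(/C(C)C)C[C@@H](O[Si](C)(C)C(C)(C)C)C#CCC1 | intermediate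
28 | (1Z,3R,5E,7E,10R)-1-bromo-10-(tert-butyldimethylsilyloxy)-5-methyl-8-(propan-2-yl)cyclotetradeca-1,5,7-trien-11-yn-3-ol | Br/C1=C\[C@H](O)C/C(C)=C/C=C(/C(C)C)C[C@@H](O[Si](C)(C)C(C)(C)C)C#CCC1 | intermediate
29 | (1Z,3R,5E,7E,10R)-1-bromo-10-(tert-butyldimethylsilyloxy)-5-methyl-8-(propan-2-yl)cyclotetradeca-1,5,7-trien-11-yn-3-yl acetate | Br/C1=C\[C@H](OC(C)=O)C/C(C)=C/C=C(/C(C)C)C[C@@H](O[Si](C)(C)C(C)(C)C)C#CCC1 | intermediate
30 | methyl (1Z,3R,5E,7E,10R)-3-acetoxy-10-(tert-butyldimethylsilyloxy)-5-methyl-8-(propan-2-yl)cyclotetradeca-1,5,7-trien-11-yne-1-carboxylate | COC(=O)/C1=C\[C@H](OC(C)=O)C/C(C)=C/C=C(/C(C)C)C[C@@H](O[Si](C)(C)C(C)(C)C)C#CCC1 | intermediate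
31 | methyl (1Z,3R,5E,7E,10R)-3-acetoxy-10-hydroxy-5-methyl-8-(propan-2-yl)cyclotetradeca-1,5,7-trien-11-yne-1-carboxylate | COC(=O)/C1=C\[C@H](OC(C)=O)C/C(C)=C/C=C(/C(C)C)C[C@@H](O)C#CCC1 | intermediate
32 | methyl (1Z,3R,5E,7E,10R,11Z)-3-acetoxy-10-hydroxy-5-methyl-8-(propan-2-yl)-11-(tributylstannyl)cyclotetradeca-1,5,7,11-tetraene-1-carboxylate | COC(=O)/C1=C\[C@H](OC(C)=O)C/C(C)=C/C=C(/C(C)C)C[C@@H](O)/C([Sn](CCCC)(CCCC)CCCC)=C/CC1 | intermediate
33 | dimethyl (1Z,3R,5E,7E,10R,11Z)-3-acetoxy-10-hydroxy-5-methyl-8-(propan-2-yl)cyclotetradeca-1,5,7,11-tetraene-1,11-dicarboxylate | COC(=O)/C1=C\[C@H](OC(C)=O)C/C(C)=C/C=C(/C(C)C)C[C@@H](O)/C(C(=O)OC)=C/CC1 | intermediate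
34 | dimethyl (1Z,3R,5E,7E,10R,11Z)-3,10-diacetoxy-5-methyl-8-(propan-2-yl)cyclotetradeca-1,5,7,11-tetraene-1,11-dicarboxylate | COC(=O)/C1=C\[C@H](OC(C)=O)C/C(C)=C/C=C(/C(C)C)C[C@@H](OC(C)=O)/C(C(=O)OC)=C/CC1 | intermediate
35 | dimethyl (1Z,3R,5S,6S,7E,10R,11Z)-3,10-diacetoxy-5,6-epoxy-5-methyl-8-(propan-2-yl)cyclotetradeca-1,7,11-triene-1,11-dicarboxylate (CNP0359666.2) | COC(=O)/C1=C\[C@H](OC(C)=O)C[C@]2(C)O[C@H]2/C=C(/C(C)C)C[C@@H](OC(C)=O)/C(C(=O)OC)=C/CC1 | target

**Totals and risks**

Total step count: 24. Longest linear sequence: 20 steps (steps 5–10, then 11–24, from 3-methylbut-1-yne); the glycidol branch is 18 steps (1–4, then 11–24).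

Steps most likely to fail:

1. Step 16. Hydroboration may stray to the conjugated C11≡C12 alkyne, intermolecular coupling may outrun ring closure, or discrimination between the two bromines may be lost. The fallback keeps the trans-selective B-alkyl Suzuki coupling at C14–C1 but runs it between two molecules, and closes the ring at C11≡C12 by ring-closing alkyne metathesis. It sets out from terminal alkyne 21. C-Methylation (n-BuLi, MeI, THF, −78 °C) would give the methyl-capped alkyne F1. The selective Swern oxidation of step 14 would give the aldehyde F2, and Ramirez olefination (CBr4, PPh3, Zn) the dibromoalkene F3. Separately, 5-iodopent-2-yne F4 (from commercial pent-3-yn-1-ol with I2, PPh3 and imidazole) would be treated with t-BuLi and then 9-methoxy-9-BBN to give the borate F5, which avoids hydroborating a conjugated enyne. Coupling of F5 with F3 (Pd(dppf)Cl2, AsPh3, aq. K3PO4, DMF, rt) at the bromine trans to C3 would give the bromo diyne F6. Alkyne metathesis with Mo(≡CC6H4OMe-4)(OSiPh3)3 and 5 Å molecular sieves in toluene would expel but-2-yne and rejoin the route at macrocyclic bromide 27.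

2. Step 24. The dioxirane may fail to distinguish the two trisubstituted alkenes C5=C6 and C7=C8, the catalyst may be mismatched with the faces of the macrocycle, or the allylic C10 acetate may be lost in the basic buffer. The fallback replaces catalyst control alone by steric editing of the substrate and a changed order of events; whether the silyl group shields C7=C8 enough is an expectation, not an established effect. It sets out from hydroxy diester 33. Silylation (TBSOTf, 2,6-lutidine, CH2Cl2, −78 °C) would give the C10 silyl ether F7, in which a bulky group next to C9 screens C7=C8 and no base-labile allylic acetate is present. Epoxidation under the conditions of step 24 would give the silylated epoxide F8. Buffered fluoride (Bu4NF/AcOH, THF, 0 °C) would free the epoxy alcohol F9. Acetylation as in step 23 would rejoin the route at target 35.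

3. Step 19. Zerovalent palladium may ionise the C3 allylic acetate, or the alkenyl- or acylpalladium intermediate may insert the diene or the alkyne across the ring before methanol captures it. The fallback avoids palladium and sets out from macrocyclic bromide 27, whose C3 oxygen is still silylated. Bromine–lithium exchange (t-BuLi, Et2O, −78 °C) and trapping with methyl chloroformate would give, with retention, the silyloxy ester F10. Direct exchange of the triethylsilyl ether for acetate (Ac2O, Sc(OTf)3 cat., MeCN, −20 °C) never liberates the C3 hydroxyl and so avoids lactonisation. It would rejoin the route at ester 30, bypassing steps 17–19.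

Further compounds
F1 | step 16 | (4R,6E,8E,11R)-4-(tert-butyldimethylsilyloxy)-9-methyl-6-(propan-2-yl)-11,12-bis(triethylsilyloxy)dodeca-6,8-dien-2-yne | CC[Si](CC)(CC)OC[C@H](O[Si](CC)(CC)CC)C/C(C)=C/C=C(/C(C)C)C[C@@H](O[Si](C)(C)C(C)(C)C)C#CC
F2 | step 16 | (2R,4E,6E,9R)-9-(tert-butyldimethylsilyloxy)-4-methyl-7-(propan-2-yl)-2-(triethylsilyloxy)dodeca-4,6-dien-10-ynal | O=C[C@H](O[Si](CC)(CC)CC)C/C(C)=C/C=C(/C(C)C)C[C@@H](O[Si](C)(C)C(C)(C)C)C#CC
F3 | step 16 | (3R,5E,7E,10R)-1,1-dibromo-10-(tert-butyldimethylsilyloxy)-5-methyl-8-(propan-2-yl)-3-(triethylsilyloxy)trideca-1,5,7-trien-11-yne | BrC(Br)=C[C@H](O[Si](CC)(CC)CC)C/C(C)=C/C=C(/C(C)C)C[C@@H](O[Si](C)(C)C(C)(C)C)C#CC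
F4 | step 16 | 5-iodopent-2-yne | CC#CCCI
F5 | step 16 | lithium 9-methoxy-9-(pent-3-yn-1-yl)-9-boranuidabicyclo[3.3.1]nonane | [Li+].CC#CCC[B-]1(OC)C2CCCC1CCC2
F6 | step 16 | (6Z,8R,10E,12E,15R)-6-bromo-15-(tert-butyldimethylsilyloxy)-10-methyl-13-(propan-2-yl)-8-(triethylsilyloxy)octadeca-6,10,12-triene-2,16-diyne | Br/C(CCC#CC)=C\[C@H](O[Si](CC)(CC)CC)C/C(C)=C/C=C(/C(C)C)C[C@@H](O[Si](C)(C)C(C)(C)C)C#CC
F7 | step 24 | dimethyl (1Z,3R,5E,7E,10R,11Z)-3-acetoxy-10-(tert-butyldimethylsilyloxy)-5-methyl-8-(propan-2-yl)cyclotetradeca-1,5,7,11-tetraene-1,11-dicarboxylate | COC(=O)/C1=C\[C@H](OC(C)=O)C/C(C)=C/C=C(/C(C)C)C[C@@H](O[Si](C)(C)C(C)(C)C)/C(C(=O)OC)=C/CC1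
F8 | step 24 | dimethyl (1Z,3R,5S,6S,7E,10R,11Z)-3-acetoxy-10-(tert-butyldimethylsilyloxy)-5,6-epoxy-5-methyl-8-(propan-2-yl)cyclotetradeca-1,7,11-triene-1,11-dicarboxylate | COC(=O)/C1=C\[C@H](OC(C)=O)C[C@]2(C)O[C@H]2/C=C(/C(C)C)C[C@@H](O[Si](C)(C)C(C)(C)C)/C(C(=O)OC)=C/CC1
F9 | step 24 | dimethyl (1Z,3R,5S,6S,7E,10R,11Z)-3-acetoxy-5,6-epoxy-10-hydroxy-5-methyl-8-(propan-2-yl)cyclotetradeca-1,7,11-triene-1,11-dicarboxylate | COC(=O)/C1=C\[C@H](OC(C)=O)C[C@]2(C)O[C@H]2/C=C(/C(C)C)C[C@@H](O)/C(C(=O)OC)=C/CC1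
F10 | step 19 | methyl (1Z,3R,5E,7E,10R)-10-(tert-butyldimethylsilyloxy)-5-methyl-8-(propan-2-yl)-3-(triethylsilyloxy)cyclotetradeca-1,5,7-trien-11-yne-1-carboxylate | COC(=O)/C1=C\[C@H](O[Si](CC)(CC)CC)C/C(C)=C/C=C(/C(C)C)C[C@@H](O[Si](C)(C)C(C)(C)C)C#CCC1
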